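**Plan**

Atom labels: ring A carries butanoyl at C1, OH at C2/C4/C6, prenyl at C3 and the CH2 bridge at C5; ring B carries the bridge at C1', OH at C2', acetyl at C3', OH at C4', CH3 at C5' and OCH3 at C6'.
Retrosynthesis: cut C3–prenyl, then C1–butanoyl, then the ring B bonds C2'–C3' and C4'–C5'. This splits ring B into a vinylketene silyl acetal (C2', C1', C6', C5', bridge already on C1') and 4-isopropoxybut-3-yn-2-one (C3', C4'). The bridge–C1' bond then leads back to 2,4,6-trihydroxybenzaldehyde and methyl 3-oxopentanoate.
Enabling feature: ring B is a hexasubstituted benzene with the acetyl carbon C3' between two oxygenated carbons (C2', C4') and the methoxy carbon C6' between the two alkyl-bearing carbons C1' and C5'. A 1,3-dimethoxy-1-silyloxydiene and a β-alkoxy ynone give exactly this pattern on [4+2] addition and aromatisation.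
Forward: ring A is present from the start. The bridge carbon is joined to the keto ester, the diene is made, ring B is closed in step 7, the benzyl and isopropyl ethers are removed, and ring A is then butanoylated and prenylated.
Stereochemistry: the target has no stereocentre and no stereogenic alkene, so nothing has to be controlled; the transient stereocentres of 5 and 14 are erased.

Key step: step 7

Remark: since the target contains no stereogenic element, "single enantiomer" is taken to mean the constitution shown.

**Route**

Step 1
Reactants: 1 2,4,6-trihydroxybenzaldehyde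
Product: 2 2,4,6-tris(benzyloxy)benzaldehyde
Conditions: BnBr (3.6 equiv), K2CO3, DMF, rt → 60 °C
Reagents that add atoms: benzyl bromide BrCc1ccccc1
Why: Williamson etherification: the formyl group makes the phenoxides poor C-nucleophiles, so in DMF all three oxygens, including the two hydrogen-bonded ortho ones on warming, should be O-benzylated.

Step 2
Reactants: 2 2,4,6-tris(benzyloxy)benzaldehyde; 3 methyl 3-oxopentanoate
Product: 5 methyl 3-oxo-2-[[2,4,6-tris(benzyloxy)phenyl]methyl]pentanoate (racemic), via alkylidene keto ester 4 (not isolated)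
Conditions: L-proline (20 mol %), Hantzsch ester (1.2 equiv), CH2Cl2–MeOH, 25–40 °C
Reagents that add atoms: none
Why: Amine-catalysed Knoevenagel condensation followed in the same flask by Hantzsch-ester conjugate reduction (three-component reductive alkylation): the alkylidene keto ester 4 is reduced as it forms, which prevents a second Michael addition of 3, and the new α-stereocentre is racemic and disappears in step 3.

Step 3
Reactants: 5 methyl 3-oxo-2-[[2,4,6-tris(benzyloxy)phenyl]methyl]pentanoate
Product: 6 methyl 3-methoxy-2-[[2,4,6-tris(benzyloxy)phenyl]methyl]pent-2-enoate (E/Z mixture)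
Conditions: NaH, THF–DMPU, 0 °C; Me2SO4, 0 °C → rt
Reagents that add atoms: dimethyl sulfate COS(=O)(=O)OC
Why: O-Alkylation of a β-keto ester enolate: a dissociated sodium enolate in THF–DMPU and the hard electrophile dimethyl sulfate favour attack through oxygen, the more so because C-methylation would have to build a quaternary carbon next to the bulky benzyl group; either enol ether geometry gives the same dienolate in step 4.

Step 4
Reactants: 6 methyl 3-methoxy-2-[[2,4,6-tris(benzyloxy)phenyl]methyl]pent-2-enoate
Product: 7 [1,3-dimethoxy-2-[[2,4,6-tris(benzyloxy)phenyl]methyl]penta-1,3-dienyl]oxy-trimethylsilane (mixture of double-bond isomers)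
Conditions: LDA (1.15 equiv), THF, −78 °C; TMSCl, −78 °C → rt; pentane, filtration under Ar, used crude
Reagents that add atoms: chlorotrimethylsilane C[Si](C)(C)Cl
Why: Kinetic γ-deprotonation of a β-alkoxy enoate (the C4 methylene is the only position whose anion is an ester dienolate) and O-silylation, the standard route to 1,3-dialkoxy-1-silyloxydienes; the moisture-sensitive diene is used crude after removal of LiCl.

Step 5
Reactants: 8 propan-2-ol; 9 trichloroethylene
Product: 10 (E)-1,2-dichloro-1-(propan-2-yloxy)ethene
Conditions: KH, THF, 0 °C → rt; then Cl2C=CHCl, −50 °C → rt; distillation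
Reagents that add atoms: none
Why: Alkoxide addition to dichloroacetylene generated in situ from trichloroethylene (net addition–elimination); anti addition gives the (E)-1,2-dichlorovinyl ether, the established precursor of alkynyl ethers.

Step 6
Reactants: 10 (E)-1,2-dichloro-1-(propan-2-yloxy)ethene; 11 N-methoxy-N-methylacetamide
Product: 13 4-(propan-2-yloxy)but-3-yn-2-one, via lithium isopropoxyacetylide 12 (not isolated)
Conditions: n-BuLi (2.2 equiv), THF, −78 → −40 °C; then 11, −78 → −20 °C; AcOH, −78 °C
Reagents that add atoms: none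
Why: n-BuLi effects β-elimination to the chloroalkynyl ether and chlorine–lithium exchange to lithium alkynyl ether 12, whose addition to the Weinreb amide stops at the chelated tetrahedral adduct, so the ynone is released only on the cold acidic quench (Weinreb ketone synthesis); the isopropyl group is chosen because it can later be removed without touching a methyl ether.

Step 7
Reactants: 7 [1,3-dimethoxy-2-[[2,4,6-tris(benzyloxy)phenyl]methyl]penta-1,3-dienyl]oxy-trimethylsilane; 13 4-(propan-2-yloxy)but-3-yn-2-one
Product: 16 1-[2-hydroxy-4-methoxy-5-methyl-6-(propan-2-yloxy)-3-[[2,4,6-tris(benzyloxy)phenyl]methyl]phenyl]ethanone, via cyclohexadiene cycloadduct 14 (not isolated), via aryl trimethylsilyl ether 15 (not isolated)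
Conditions: PhMe, −20 → 45 °C, Ar; then 1 M HCl, THF, 0 °C → rt
Reagents that add atoms: none
Why: Proposed new method: the C4 terminus of the vinylketene silyl acetal (largest HOMO coefficient, the α-carbon C2 being fully substituted) should add to the alkoxy-bearing β-carbon of the ynone and the resulting allenolate carbon should bond to the acetal carbon C1, either in one asynchronous [4+2] event or by Mukaiyama–Michael addition followed by 6-exo-trig capture of the silyloxy(methoxy)carbenium ion; cyclohexa-1,4-diene 14 then loses methanol across C1/C4 and aryl silyl ether 15 is hydrolysed to the acetyl-chelated phenol. The closest known reaction type is the Diels–Alder addition and aromatisation of 1,3-dimethoxy-1-silyloxybutadienes with acetylenic ketones, esters and quinones, which gives resorcinol monomethyl ethers; new here is a β-alkoxy ynone as the dienophile, which would deliver the third ring oxygen. Ring B is closed as a six-membered carbocycle by [4+2] cycloaddition, the two new bonds being C2'–C3' and C4'–C5'. No stereocentre survives, because C1 and C4 of 14 become aromatic, so diene geometry and adduct configuration are immaterial. The step needs head-to-tail regioselectivity, which the ketene-acetal polarisation of the diene and the conjugate-acceptor polarisation of the ynone should impose in the same sense, and it needs a temperature below the retro-ene threshold of the isopropyl ynol ether, which the high nucleophilicity of the diene should allow.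

Step 8
Reactants: 16 1-[2-hydroxy-4-methoxy-5-methyl-6-(propan-2-yloxy)-3-[[2,4,6-tris(benzyloxy)phenyl]methyl]phenyl]ethanone
Product: 17 1-[2,6-dihydroxy-4-methoxy-3-methyl-5-[(2,4,6-trihydroxyphenyl)methyl]phenyl]ethanone
Conditions: BCl3 (8 equiv), C6HMe5 (10 equiv), CH2Cl2, −78 → 0 °C; MeOH then H2O
Reagents that add atoms: none
Why: Boron trichloride dealkylation: benzyl ethers cleave at −78 °C with pentamethylbenzene intercepting the benzyl cations before they can C-benzylate the liberated phloroglucinol ring, the secondary isopropyl ether ionises on warming to 0 °C, and the primary C6' methyl ether, which has no chelating neighbour, should remain intact at this temperature.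

Step 9
Reactants: 17 1-[2,6-dihydroxy-4-methoxy-3-methyl-5-[(2,4,6-trihydroxyphenyl)methyl]phenyl]ethanone; 18 butanoyl chloride
Product: 19 1-[3-[(3-acetyl-2,4-dihydroxy-6-methoxy-5-methylphenyl)methyl]-2,4,6-trihydroxyphenyl]butan-1-one
Conditions: AlCl3 (5 equiv), CH2Cl2–PhNO2, 0 °C → rt; 1 M HCl work-up
Reagents that add atoms: none
Why: Friedel–Crafts acylation: ring B has no free position, the two free positions of ring A are equivalent, and the first acyl group deactivates the ring against a second, so a single monoketone is expected.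

Step 10
Reactants: 19 1-[3-[(3-acetyl-2,4-dihydroxy-6-methoxy-5-methylphenyl)methyl]-2,4,6-trihydroxyphenyl]butan-1-one; 20 prenyl bromide (1-bromo-3-methylbut-2-ene)
Product: 21 1-[3-[(3-acetyl-2,4-dihydroxy-6-methoxy-5-methylphenyl)methyl]-2,4,6-trihydroxy-5-(3-methylbut-2-en-1-yl)phenyl]butan-1-one
Conditions: DBU (1.1 equiv), THF, 0 °C → rt; dilute HCl work-up
Reagents that add atoms: none
Why: C-Alkylation of an acylphloroglucinol phenolate with an allylic bromide: ring A of 19 is the most acidic and most C-nucleophilic part of the molecule and C3 is the only unsubstituted aromatic carbon, so only one C-prenyl isomer can form, while the mild amidine base at low temperature limits O-alkylation and bridge scrambling.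

**Compound list**

1 | 2,4,6-trihydroxybenzaldehyde | O=Cc1c(O)cc(O)cc1O | starting material
2 | 2,4,6-tris(benzyloxy)benzaldehyde | O=Cc1c(OCc2ccccc2)cc(OCc2ccccc2)cc1OCc1ccccc1 | intermediate
3 | methyl 3-oxopentanoate | CCC(=O)CC(=O)OC | starting material
4 | methyl 3-oxo-2-[[2,4,6-tris(benzyloxy)phenyl]methylidene]pentanoate (E/Z mixture, not isolated) | CCC(=O)C(=Cc1c(OCc2ccccc2)cc(OCc2ccccc2)cc1OCc1ccccc1)C(=O)OC | intermediate
5 | methyl 3-oxo-2-[[2,4,6-tris(benzyloxy)phenyl]methyl]pentanoate (racemic) | CCC(=O)C(Cc1c(OCc2ccccc2)cc(OCc2ccccc2)cc1OCc1ccccc1)C(=O)OC | intermediate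
6 | methyl 3-methoxy-2-[[2,4,6-tris(benzyloxy)phenyl]methyl]pent-2-enoate (E/Z mixture) | CCC(OC)=C(Cc1c(OCc2ccccc2)cc(OCc2ccccc2)cc1OCc1ccccc1)C(=O)OC | intermediate
7 | [1,3-dimethoxy-2-[[2,4,6-tris(benzyloxy)phenyl]methyl]penta-1,3-dienyl]oxy-trimethylsilane (mixture of double-bond isomers) | COC(O[Si](C)(C)C)=C(Cc1c(OCc2ccccc2)cc(OCc2ccccc2)cc1OCc1ccccc1)C(OC)=CC | intermediate
8 | propan-2-ol | CC(C)O | starting material
9 | trichloroethylene | ClC=C(Cl)Cl | starting material
10 | (E)-1,2-dichloro-1-(propan-2-yloxy)ethene | Cl/C=C(/Cl)OC(C)C | intermediate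
11 | N-methoxy-N-methylacetamide | CON(C)C(C)=O | starting material
12 | lithium (propan-2-yloxy)ethynide (not isolated) | [Li]C#COC(C)C | intermediate
13 | 4-(propan-2-yloxy)but-3-yn-2-one | CC(C)OC#CC(C)=O | intermediate
14 | 1-[6-methoxy-4-methoxy-3-methyl-2-(propan-2-yloxy)-6-(trimethylsilyloxy)-5-[[2,4,6-tris(benzyloxy)phenyl]methyl]cyclohexa-1,4-dien-1-yl]ethanone (diastereomer mixture, not isolated) | COC1(O[Si](C)(C)C)C(Cc2c(OCc3ccccc3)cc(OCc3ccccc3)cc2OCc2ccccc2)=C(OC)C(C)C(OC(C)C)=C1C(C)=O | intermediate
15 | 1-[4-methoxy-5-methyl-6-(propan-2-yloxy)-2-(trimethylsilyloxy)-3-[[2,4,6-tris(benzyloxy)phenyl]methyl]phenyl]ethanone (not isolated) | CC(=O)c1c(O[Si](C)(C)C)c(Cc2c(OCc3ccccc3)cc(OCc3ccccc3)cc2OCc2ccccc2)c(OC)c(C)c1OC(C)C | intermediate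
16 | 1-[2-hydroxy-4-methoxy-5-methyl-6-(propan-2-yloxy)-3-[[2,4,6-tris(benzyloxy)phenyl]methyl]phenyl]ethanone | CC(=O)c1c(O)c(Cc2c(OCc3ccccc3)cc(OCc3ccccc3)cc2OCc2ccccc2)c(OC)c(C)c1OC(C)C | intermediate
17 | 1-[2,6-dihydroxy-4-methoxy-3-methyl-5-[(2,4,6-trihydroxyphenyl)methyl]phenyl]ethanone | CC(=O)c1c(O)c(Cc2c(O)cc(O)cc2O)c(OC)c(C)c1O | intermediate
18 | butanoyl chloride | CCCC(Cl)=O | starting material
19 | 1-[3-[(3-acetyl-2,4-dihydroxy-6-methoxy-5-methylphenyl)methyl]-2,4,6-trihydroxyphenyl]butan-1-one | CCCC(=O)c1c(O)cc(O)c(Cc2c(O)c(C(C)=O)c(O)c(C)c2OC)c1O | intermediate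
20 | prenyl bromide (1-bromo-3-methylbut-2-ene) | CC(C)=CCBr | starting material
21 | 1-[3-[(3-acetyl-2,4-dihydroxy-6-methoxy-5-methylphenyl)methyl]-2,4,6-trihydroxy-5-(3-methylbut-2-en-1-yl)phenyl]butan-1-one (CNP0109173.0) | CCCC(=O)c1c(O)c(CC=C(C)C)c(O)c(Cc2c(O)c(C(C)=O)c(O)c(C)c2OC)c1O | target

**Step count and risks**

Total steps: 10. Longest linear sequence: 8 steps (1, 2, 3, 4, 7, 8, 9, 10) from 2,4,6-trihydroxybenzaldehyde; the ynone arm is 2 steps (5, 6).

Steps most likely to fail:

Step 7 (proposed new method). The donor-substituted ynone may be too weak an acceptor to react below the temperature at which the ynol ether fragments by retro-ene loss of propene. The reaction may also stop after the first C–C bond, through silyl transfer to the allenolate, or be diverted into [2+2] addition across the ketene acetal double bond. Fallback with known chemistry: ring B would be brought in as a finished arene and joined to ring A by Friedel–Crafts benzylation. It sets out from aldehyde 2, which is reduced (NaBH4, THF–MeOH, 0 °C) to [2,4,6-tris(benzyloxy)phenyl]methanol F1. Separately, commercial 2,4,6-trihydroxyacetophenone is C-methylated (MeI, NaOMe, MeOH) to 1-(2,4,6-trihydroxy-3-methylphenyl)ethanone F2. Selective O-methylation of the non-chelated 4-OH (Me2SO4, 1 equiv, K2CO3, acetone) then gives 1-(2,6-dihydroxy-4-methoxy-3-methylphenyl)ethanone F3, whose only free ring position is the future C1'. Acid-catalysed benzylation of F3 (in excess) with F1 (cat. Sc(OTf)3, CH2Cl2, 0 °C) should give 1-[2,6-dihydroxy-4-methoxy-3-methyl-5-[[2,4,6-tris(benzyloxy)phenyl]methyl]phenyl]ethanone F4. Hydrogenolysis (H2, Pd/C, EtOAc–MeOH) then returns to the route at compound 17.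

Step 10. With five phenols present, O-alkylation on either ring, over-alkylation with dearomatisation at a substituted carbon, or base-induced scission and redistribution of the methylene bridge may compete with C-prenylation. Fallback: halogenation and cross-coupling in place of phenolate alkylation. It sets out from compound 19, whose single aromatic C–H is iodinated (NIS, MeCN, 0 °C) to 1-[3-[(3-acetyl-2,4-dihydroxy-6-methoxy-5-methylphenyl)methyl]-2,4,6-trihydroxy-5-iodophenyl]butan-1-one F5. Stille coupling with tributyl(3-methylbut-2-en-1-yl)stannane (Pd(PPh3)4, DMF, 60 °C), which couples at the unsubstituted allyl terminus, returns to the route at target 21.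

Step 9. Aluminium chloride acting on the free polyphenol may cause ipso-protonation and cleavage or redistribution of the diarylmethane bridge, O-acylation, or loss of the hindered methyl ether. Fallback: acylation before deprotection, without a metal Lewis acid. It sets out from compound 16, which is acylated on the tribenzyloxy ring with the mixed anhydride from butanoic acid and trifluoroacetic anhydride (CH2Cl2, 0 °C → rt) to 1-[3-[[3-acetyl-2-hydroxy-6-methoxy-5-methyl-4-(propan-2-yloxy)phenyl]methyl]-2,4,6-tris(benzyloxy)phenyl]butan-1-one F6. Dealkylation under the conditions of step 8 (BCl3, C6HMe5, CH2Cl2, −78 → 0 °C) returns to the route at compound 19.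

**Further compounds**

F1 | step 7 | [2,4,6-tris(benzyloxy)phenyl]methanol | OCc1c(OCc2ccccc2)cc(OCc2ccccc2)cc1OCc1ccccc1
F2 | step 7 | 1-(2,4,6-trihydroxy-3-methylphenyl)ethanone | CC(=O)c1c(O)cc(O)c(C)c1O
F3 | step 7 | 1-(2,6-dihydroxy-4-methoxy-3-methylphenyl)ethanone | CC(=O)c1c(O)cc(OC)c(C)c1O
F4 | step 7 | 1-[2,6-dihydroxy-4-methoxy-3-methyl-5-[[2,4,6-tris(benzyloxy)phenyl]methyl]phenyl]ethanone | CC(=O)c1c(O)c(Cc2c(OCc3ccccc3)cc(OCc3ccccc3)cc2OCc2ccccc2)c(OC)c(C)c1O
F5 | step 10 | 1-[3-[(3-acetyl-2,4-dihydroxy-6-methoxy-5-methylphenyl)methyl]-2,4,6-trihydroxy-5-iodophenyl]butan-1-one | CCCC(=O)c1c(O)c(I)c(O)c(Cc2c(O)c(C(C)=O)c(O)c(C)c2OC)c1O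
F6 | step 9 | 1-[3-[[3-acetyl-2-hydroxy-6-methoxy-5-methyl-4-(propan-2-yloxy)phenyl]methyl]-2,4,6-tris(benzyloxy)phenyl]butan-1-one | CCCC(=O)c1c(OCc2ccccc2)cc(OCc2ccccc2)c(Cc2c(O)c(C(C)=O)c(OC(C)C)c(C)c2OC)c1OCc1ccccc1
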